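We have no constants for the steps, so we reckon from the charges and two runs.

common to all: substrate 0.17 M; initiator 5.1 mM

| flask | solid reagent | remark | time |
|---|---|---|---|
| larch | 0.076 M | run made earlier |  |
| alder | 0.31 M | run made earlier |  |
| flask | 0.153 M |  | 4.0 d |

- larch (time / d: product / %, substrate / %): 0.417: 40, 58; 0.625: 47, 55; 1.04: 45, 56; 1.67: 45, 55; 3.00: 44, 53; 5.00: 46, 56
- alder (time / d: product / %, substrate / %): 0.417: 39, 61; 0.625: 51, 50; 1.04: 68, 30; 1.67: 86, 14; 3.00: 95, 3; 5.00: 100, 1

(each reading ± 1.5 percentage points)

- the product standing at 4.0 d, as a percentage of the substrate charged
- the change that raises the amount of product at 4.0 d, in percent of the substrate charged most ("none" if none brings more than 2 percentage points) (gamma / zeta / none)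
- amount of product at 4.0 d, in percent of the substrate charged, after gamma

- gamma: doubling the dissolution coefficient of the solid reagent, all else as stated
- zeta: doubling the solubility of the solid reagent, all else as stated

- as a solid, counted per litre of solution: solid reagent
- the earlier runs were read with a standard deviation of 1.5 percentage points
- on the list of suspects stand: initiator -> 2 initiating radical; substrate + initiating radical <-> chain carrier; coupling partner + chain carrier -> product + initiating radical; 2 initiating radical -> ended chains; solid reagent <-> coupling partner
- at the start none of the solid reagent is in solution

The larch run stops early: its product reads 47 % at 0.625 d and 46 % at 5.00 d. If one solid reagent makes one product, solid reagent is the limiting reagent whenever its charge lies below the substrate charge, and one number follows. For this flask L is 10.0 %, the substrate charge less the solid charge, divided by the substrate charge: the part of the substrate with no partner. For the larch run L is 55.3 %, and its late substrate reads 53 % to 56 %. The alder run has more solid than substrate, and its substrate reads 1 % at 5.00 d.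

But L says where the flask stops, not when. Alder substrate falls from 61 % to 14 % between 0.417 d and 1.67 d, a first-order constant of 1.17 /d. At that pace this flask reaches L after 1.96 d, earlier than 4.0 d. So we expect 90.0 % product, and neither gamma nor zeta enters L.

The forecast gives 90 % (87 % to 91 %), best change none, and 90 % after gamma: “Neither faster dissolution nor higher solubility changes the stoichiometric limit”.

The flask gives 90.0 %, best change none, and 90.0 % after gamma. At 2.00 d solid reagent stands at 0 % of its charge, with product already at 90.0 %. At 4.00 d substrate stands at 9.86 % and chain carrier at 0.137 %, together against an L of 10.0 %.

    initiator → 2 initiating radical (k = 0.00327 /h)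
    substrate + initiating radical ⇌ chain carrier (K = 3.35 × 10⁵ /M, k = 1.05 × 10⁶ /M/h)
    coupling partner + chain carrier → product + initiating radical (k = 3.91 × 10⁵ /M/h)
    2 initiating radical → ended chains (k = 2.00 × 10⁶ /M/s)
    solid reagent ⇌ coupling partner, rate k5*(cs5 - [coupling partner]) while solid is left; crystals form when [coupling partner] > cs5 (solubility = 0.150 M, k = 0.106 /h)

A neighbour flask, charged with 0.061 M of solid reagent, has an L of 64.1 %. Computed, that neighbour holds 63.3 % substrate, 0.831 % chain carrier and 35.9 % product at 4.00 d.

The numbers in the tables come from a simulation for substances that don't exist; scatter was added.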